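## Analysis of the target

The target 37 is a 14-membered lactone. Ring atoms are O1 and C1–C13, counted from the lactone carbonyl C1 to the carbinol C13 that carries the ring oxygen; the side chain runs from C14 to C24. It carries a carboxymethyl arm on C3, a methyl group on C9, a free hydroxyl on C11 and a 2-hydroxyundecyl chain on C13 (hydroxyl on C15).

There are three stereocentres, 11S, 13R and 15S. O11 and O13 are syn and O13 and O15 are anti, so C11 and C15 stand in a 1,5-anti relation around C13. O13 alone is acylated and has to be told apart from its two neighbours.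

The ring holds three E double bonds: C2=C3 (trisubstituted, conjugated, ring carbons C1 and C4 cis), C5=C6 (disubstituted) and C8=C9 (trisubstituted). They are separated only by the methylenes C4 and C7. Both methylenes are doubly allylic, and C4 is also vinylogous to the ester, so base, strong acid or metal hydrides can pull any of the alkenes into conjugation.

The C1 ester and the arm carboxyl on C3 form a glutaconic half-ester. Once the acid is free, base would shift C2=C3 towards the arm or scramble its geometry, so the acid has to be set free last and without base.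

The difficulties are the closure of the macrocycle, the position and E geometry of C5=C6 between C4 and C7, and the acylation of O13 by an acid that isomerises easily. The plan rests on C5=C6, the only unbranched alkene of the ring. It is made as the C5≡C6 triple bond by ring-closing alkyne metathesis and reduced to the E alkene afterwards.

## Retrosynthetic reasoning

**Arm acid (37 back to 33).** Only functional groups change. The acid of 37 is traced through the bis-silyl acid 36 and the aldehyde 35 to the primary alcohol 34 and its silyl ether 33. The arm is carried as a protected alcohol because a glutaconate would not survive the basic or metal-mediated steps before it. The forward steps have to free one primary silyl ether beside two secondary ones, oxidise in two stages without base, and desilylate last.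

**C5=C6 (33 back to 30).** The E alkene is traced to the triple bond of cycloalkyne 30. Trans-addition of a silane (31 and 32) followed by protodesilylation fixes E geometry by mechanism, wherever silicon sits. Alkene metathesis at this position of a 14-membered ring could not guarantee that, and its carbenes and hydrides could move the skipped alkenes.

**Ring closure (30 back to 29).** The C5≡C6 bond is cut, which opens the ring to the diyne ester 29 with a methyl-capped alkyne on C4 and on C7. The cut lies between two sp carbons far from every stereocentre, and the catalyst that closes it ignores alkenes, the enoate and silyl ethers. The forward step must favour ring closure over oligomerisation and loses the two methyl caps as a volatile alkyne.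

**Ester C1–O13 (29 back to 18 and 28).** Acid 28 has a C4 methylene that is both γ to the carboxyl and propargylic. Acyl activation could deconjugate or scramble it through a vinylketene. The ester is therefore formed by Mitsunobu displacement, in which the acid acts only as a carboxylate nucleophile. This inverts C13, so alcohol 18 is made epimeric at that carbon.

**Acid fragment (28 back to 19).** The C4–C5 bond is cut between the allylic bromide 26 and propyne 16 (copper-mediated alkynylation, ester 27, then hydrolysis). An alkynyl nucleophile on an allylic electrophile is the regiochemically safe way to a skipped enyne. The cis relation of C1 and C4 in 26 is taken from a ring: butenolide 24 is opened to the bromo ester 25 and re-silylated. The butenolide comes from the Z-iodoenoate 22 by a hydroxymethylating cross-coupling and lactonisation of 23. The iodoenoate comes from ynoate 21 by anti hydroiodination, and 21 from the alkyne 19 through its acetylide 20.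

**Skipped enyne of the alcohol (18 back to 11).** Alcohol 18 is the desilylated form of 17. The C6–C7 bond is cut between allylic bromide 15 and 16, and 15 comes from allylic alcohol 14. The C7–C8 bond and the C9 methyl are traced to the terminal alkyne 11 by syn-methylalumination (alane 12, alanate 13) and capture of a one-carbon electrophile. This fixes C8=C9 as E.

**Triol (11 back to 1).** The three carbinols are made one by one by reagent-controlled additions, so that each oxygen is protected as it appears and O13 gets its own temporary group.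
- C10–C11 is cut (11 and 10 back to aldehyde 9, asymmetric propargylation).
- C12–C13 is cut (9, via 8 and 7, back to 6 and aldehyde 5, asymmetric allylation).
- C14–C15 is cut (5, via 4 and 3, back to 2 and decanal 1, asymmetric allylation).

Directed reductions were not used because they leave 1,3-diols in which O13 cannot be distinguished.

## Alternatives that were turned down

**Alternative 1:** Aldolase assembly of the C9–C14 diol.
- Disconnection: C10–C11 and C12–C13 are cut as two aldol bonds, reducing the C9–C14 segment to chloroacetaldehyde (A2) and two molecules of acetaldehyde (A3).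
- Forward key step: the aldolase DERA adds A3 twice in sequence to A2. The product rests as the six-membered lactol of (3R,5S)-6-chloro-3,5-dihydroxyhexanal (A1), with C13 and C11 in the syn relation the target needs.
- For: it is catalytic, takes one step from two-carbon feedstocks and needs no chiral reagent. The lactol ties up O13 while O11 stays free, so the differentiation that costs the chosen route a temporary silyl group (steps 5 and 12) comes for nothing. On stereochemical economy for C11 and C13 it is clearly stronger than steps 4–8.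
- Against: it closes no ring and does not address C5=C6, C2=C3 or the macrocyclisation. C9 arrives as a lactol carbon that must still become the methyl-bearing E alkene, through a methyl ketone and an olefination with no geometric control. C14 arrives as a chloride next to O13 and must be joined to C15–C24 with C15 set separately.
- Comparison: the chosen strategy spends more steps on the triol, but its key step settles ring, alkene position and, after trans-reduction, geometry. A1 would be a building block inside such a route, not a replacement for it.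

**Alternative 2:** Evans–Tishchenko macrolactonisation.
- Disconnection: the O13–C1 ester bond is cut together with the C15–H bond, leading to the open-chain hydroxy keto enal A5 (C1 aldehyde, free O11 and O13, C15 ketone).
- Forward key step: under samarium catalysis O13 adds to the aldehyde, and the hemiacetal hydrogen passes through a six-membered samarium-bridged chair to the C15 ketone. This forms the lactone, closes the 14-membered ring and sets C15 anti to C13 in macrolactone A4.
- For: ring, ester and a stereocentre come from one redox-neutral step. O13 ends acylated and O15 free with no protecting-group differentiation and no carboxyl activation. On these points it is stronger than steps 5, 12 and 20 and would shorten the triol sector.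
- Against: A5 must already hold the whole skipped triene, including E-C5=C6, in an open chain, so the hardest alkene is left unsolved. The aldehyde is a β,β-disubstituted enal whose hemiacetal is disfavoured and whose C4 methylene is doubly activated. A one-electron samarium reductant can reduce the enal or start pinacol coupling. Retro-aldol cleavage between C13 and C15 and intermolecular Tishchenko oligomerisation compete at macrocyclisation dilution.
- Comparison: the chosen route is longer but separates the risks. C5=C6 is created on the ring by a catalyst that tolerates everything else, and its geometry is set by a separate, mechanistically fixed step.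

**Alternative 3:** Ester-directed C–H allylation at C3–C4.
- Disconnection: the C3–C4 bond is cut, leading to A7, the C13 ester of an (E)-5-silyloxypent-2-enoic acid whose chain ends in a vinyl group (C4=C5) with a methyl carbonate on C6.
- Forward key step: a cationic Cp*-rhodium catalyst (trivalent rhodium), directed by the ester carbonyl, cleaves the C3–H bond cis to it. The rhodacycle inserts the terminal alkene to form C3–C4, and β-oxygen elimination of the carbonate creates C5=C6 and closes the ring to macrolactone A6, which is identical with 33.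
- For: ring, C3–C4 bond and C5=C6 form in one step. No alkyne reduction (step 22) is needed, and the acid fragment is a plain E-enoate in place of steps 13–19. The C2=C3 geometry follows from the cis C–H bond. In step economy it is stronger than the chosen strategy.
- Against: an ester is a weak director for alkenyl C–H cleavage. The rhodacycle must capture an alkene at the far end of its own chain, a macrocyclic insertion without a counterpart among the intermolecular allylations. The geometry of C5=C6 is decided by β-oxygen elimination inside the forming ring and is not secured. The cationic rhodium and silver salts can move the new 1,4-diene into conjugation.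
- Comparison: the chosen strategy gives away a few steps after ring closure and a longer acid fragment. In return it closes the ring by a reaction class established for macrocyclic lactones and sets E geometry by trans-addition, not by ring conformation.

Key step: step 21

## Route

Remarks on the chemistry:
- TBS = tert-butyldimethylsilyl, TES = triethylsilyl; atom numbers C1–C24 are those of the target.
- Boron, aluminium and tin alkoxides or carboxylates that are only hydrolysed on work-up are counted as the work-up forms of the products.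
- The acid is joined to O13 with inversion (step 20), so the alcohol branch is made epimeric at C13.

Step 1
Reactants: 1 decanal
Product: 2 (4S)-tridec-1-en-4-ol
Conditions: (+)-Ipc2BOMe, allylMgBr, Et2O, −78 °C → rt; then 1, −78 °C; NaOH, H2O2
Reagents that add atoms: allylmagnesium bromide, C=CC[Mg]Br
Why: Brown allylation: (+)-Ipc2B(allyl), made in the flask, adds through a chair-like six-membered transition state to the Re face of the aldehyde, which sets C15 as S. The aldehyde is achiral, so the reagent is the only control element.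

Step 2
Reactants: 2 (4S)-tridec-1-en-4-ol
Product: 3 (4S)-4-(TBS-oxy)tridec-1-ene
Conditions: TBSCl, imidazole, DMF, rt
Reagents that add atoms: tert-butyldimethylsilyl chloride, CC(C)(C)[Si](C)(C)Cl
Why: Silylation of a secondary alcohol; the TBS group on O15 is meant to stay until the last step.

Step 3
Reactants: 3 (4S)-4-(TBS-oxy)tridec-1-ene
Product: 5 (3S)-3-(TBS-oxy)dodecanal, via secondary ozonide 4 (not isolated)
Conditions: O3, CH2Cl2, −78 °C; PPh3, −78 °C → rt
Reagents that add atoms: ozone, [O-][O+]=O
Why: Ozonolysis with reductive work-up cleaves the terminal alkene to the C13 aldehyde; the silyl ether and C15 are not affected.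

Step 4
Reactants: 5 (3S)-3-(TBS-oxy)dodecanal
Product: 6 (4R,6S)-6-(TBS-oxy)pentadec-1-en-4-ol
Conditions: (+)-Ipc2BOMe, allylMgBr, Et2O, −78 °C → rt; then 5, −78 °C; NaOH, H2O2
Reagents that add atoms: allylmagnesium bromide, C=CC[Mg]Br
Why: Second Brown allylation; the same (+)-Ipc2B(allyl) again attacks the Re face, which here gives the 4R carbinol (O13 syn to O15). This is the C13 epimer of the target on purpose, because step 20 inverts this centre; reagent control should override the weak 1,3-induction of the β-silyloxy group.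

Step 5
Reactants: 6 (4R,6S)-6-(TBS-oxy)pentadec-1-en-4-ol
Product: 7 (4R,6S)-6-(TBS-oxy)-4-(TES-oxy)pentadec-1-ene
Conditions: TESCl, imidazole, CH2Cl2, 0 °C
Reagents that add atoms: triethylsilyl chloride, CC[Si](CC)(CC)Cl
Why: O13 receives a silyl group that mild acid removes beside secondary TBS ethers; this keeps O13 distinct from O11 and O15.

Step 6
Reactants: 7 (4R,6S)-6-(TBS-oxy)-4-(TES-oxy)pentadec-1-ene
Product: 9 (3S,5S)-5-(TBS-oxy)-3-(TES-oxy)tetradecanal, via secondary ozonide 8 (not isolated)
Conditions: O3, CH2Cl2, −78 °C; PPh3, −78 °C → rt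
Reagents that add atoms: ozone, [O-][O+]=O
Why: Ozonolysis with reductive work-up gives the C11 aldehyde; it is used at once to avoid β-elimination of the silyloxy group.

Step 7
Reactants: 9 (3S,5S)-5-(TBS-oxy)-3-(TES-oxy)tetradecanal
Product: 10 (4S,6R,8S)-8-(TBS-oxy)-6-(TES-oxy)heptadec-1-yn-4-ol
Conditions: (−)-Ipc2BOMe, allenylMgBr, Et2O, −78 °C; then 9, −78 °C; NaOH, H2O2, 0 °C (brief)
Reagents that add atoms: allenylmagnesium bromide, C=C=C[Mg]Br
Why: Brown-type allenylboration: the allenylborane reacts through a six-membered SE2′ transition state, so the C10–C11 bond forms at the γ-carbon and a terminal alkyne results. The (−)-Ipc2B series delivers C10 to the Si face, as its allyl analogue does, which sets C11 as S (anti to O13 here, syn after the inversion of step 20).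

Step 8
Reactants: 10 (4S,6R,8S)-8-(TBS-oxy)-6-(TES-oxy)heptadec-1-yn-4-ol
Product: 11 (4S,6S,8S)-4,8-bis(TBS-oxy)-6-(TES-oxy)heptadec-1-yne
Conditions: TBSOTf, 2,6-lutidine, CH2Cl2, −78 → 0 °C
Reagents that add atoms: tert-butyldimethylsilyl triflate, CC(C)(C)[Si](C)(C)OS(=O)(=O)C(F)(F)F
Why: Silylation of the hindered homopropargylic alcohol with the triflate and a non-nucleophilic base; the TES ether does not exchange at low temperature.

Step 9
Reactants: 11 (4S,6S,8S)-4,8-bis(TBS-oxy)-6-(TES-oxy)heptadec-1-yne
Product: 14 (2E,5S,7S,9S)-5,9-bis(TBS-oxy)-3-methyl-7-(TES-oxy)octadec-2-en-1-ol, via alkenyldimethylalane 12 (not isolated), via lithium alkenylalanate 13 (not isolated)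
Conditions: Me3Al, Cp2ZrCl2 (cat.), CH2Cl2, 0 °C → rt; evaporate; n-BuLi, THF, −78 °C; (CH2O)n, −78 °C → rt
Reagents that add atoms: trimethylaluminium, C[Al](C)C; formaldehyde (as paraformaldehyde), C=O
Why: Negishi zirconium-catalysed carboalumination adds methyl and aluminium syn across the terminal alkyne with methyl on the internal carbon, which fixes C8=C9 as E. The alanate formed with n-BuLi transfers its alkenyl group to formaldehyde with retention and supplies C7.

Step 10
Reactants: 14 (2E,5S,7S,9S)-5,9-bis(TBS-oxy)-3-methyl-7-(TES-oxy)octadec-2-en-1-ol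
Product: 15 (2E,5S,7S,9S)-1-bromo-5,9-bis(TBS-oxy)-3-methyl-7-(TES-oxy)octadec-2-ene
Conditions: CBr4, PPh3, CH2Cl2, −20 → 0 °C
Reagents that add atoms: carbon tetrabromide, BrC(Br)(Br)Br
Why: Appel reaction; the primary allylic alkoxyphosphonium ion is displaced by bromide at C7 (SN2) without allylic transposition, and the conditions are neutral for the silyl ethers.

Step 11
Reactants: 15 (2E,5S,7S,9S)-1-bromo-5,9-bis(TBS-oxy)-3-methyl-7-(TES-oxy)octadec-2-ene; 16 propyne
Product: 17 (5E,8S,10S,12S)-8,12-bis(TBS-oxy)-6-methyl-10-(TES-oxy)henicos-5-en-2-yne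
Conditions: 16 (excess), CuI (cat.), NaI (cat.), Cs2CO3, DMF, rt
Reagents that add atoms: none
Why: Copper-catalysed alkynylation of an allylic bromide: the copper acetylide substitutes at the primary C7 carbon, since attack at C9 would create a quaternary centre. This gives the skipped enyne with the C6–C7 bond and the methyl cap.

Step 12
Reactants: 17 (5E,8S,10S,12S)-8,12-bis(TBS-oxy)-6-methyl-10-(TES-oxy)henicos-5-en-2-yne
Product: 18 (5E,8S,10S,12S)-8,12-bis(TBS-oxy)-6-methylhenicos-5-en-2-yn-10-ol
Conditions: PPTS (cat.), MeOH/CH2Cl2, 0 °C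
Reagents that add atoms: none
Why: Acid-catalysed methanolysis removes the secondary TES ether much faster than secondary TBS ethers, which frees O13 alone; the skipped enyne is stable to this mild acid.

Step 13
Reactants: 19 tert-butyl(but-3-yn-1-yloxy)dimethylsilane
Product: 21 methyl 5-(TBS-oxy)pent-2-ynoate, via lithium acetylide 20 (not isolated)
Conditions: n-BuLi, THF, −78 °C; ClCO2Me, −78 → 0 °C
Reagents that add atoms: methyl chloroformate, COC(Cl)=O
Why: Acylation of a lithium acetylide with a chloroformate; it supplies C1 and makes the alkyne an acceptor for the next step.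

Step 14
Reactants: 21 methyl 5-(TBS-oxy)pent-2-ynoate
Product: 22 methyl (2Z)-3-iodo-5-(TBS-oxy)pent-2-enoate
Conditions: NaI, AcOH (2 equiv), MeCN, 70 °C
Reagents that add atoms: sodium iodide, [Na+].[I-]
Why: Hydroiodination of a 2-ynoate: iodide adds to C3 in conjugate fashion and the allenolate is protonated anti, so iodine ends cis to the ester (2Z). The small amount of acetic acid in acetonitrile should spare the primary silyl ether.

Step 15
Reactants: 22 methyl (2Z)-3-iodo-5-(TBS-oxy)pent-2-enoate
Product: 24 4-[2-(TBS-oxy)ethyl]furan-2(5H)-one, via hydroxy ester 23 (not isolated)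
Conditions: Bu3SnCH2OH, Pd(PPh3)4 (cat.), dioxane, 90 °C; then PPTS (cat.), 60 °C
Reagents that add atoms: (tributylstannyl)methanol, OC[Sn](CCCC)(CCCC)CCCC
Why: Stille coupling at zerovalent palladium proceeds with retention at the alkenyl iodide, so the hydroxymethyl carbon (C4) ends cis to C1 and the cis hydroxy ester 23 lactonises. The ring of 24 stores the C1/C4 cis relation.

Step 16
Reactants: 24 4-[2-(TBS-oxy)ethyl]furan-2(5H)-one
Product: 25 methyl (2Z)-4-bromo-3-(2-hydroxyethyl)but-2-enoate
Conditions: AcBr, MeOH, 0 °C → rt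
Reagents that add atoms: acetyl bromide (bromine, through HBr formed with methanol), CC(Br)=O; methanol, CO
Why: Ring-opening bromination of a lactone with HBr in an alcohol, as practised on γ-butyrolactone: bromide cleaves the protonated lactone at the allylic O–CH2 bond and Fischer esterification with the solvent blocks the way back. The double bond is not touched, so the cis C1/C4 (2Z) geometry is kept; the silyl ether is lost by acid methanolysis and is put back in step 17.

Step 17
Reactants: 25 methyl (2Z)-4-bromo-3-(2-hydroxyethyl)but-2-enoate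
Product: 26 methyl (2Z)-4-bromo-3-[2-(TBS-oxy)ethyl]but-2-enoate
Conditions: TBSOTf, 2,6-lutidine, CH2Cl2, −78 °C
Reagents that add atoms: tert-butyldimethylsilyl triflate, CC(C)(C)[Si](C)(C)OS(=O)(=O)C(F)(F)F
Why: Silylation with the triflate and a hindered base at low temperature avoids nucleophiles such as imidazole that would attack the allylic bromide, and stops the free hydroxyl from closing onto C4.

Step 18
Reactants: 26 methyl (2Z)-4-bromo-3-[2-(TBS-oxy)ethyl]but-2-enoate; 16 propyne
Product: 27 methyl (2E)-3-[2-(TBS-oxy)ethyl]hept-2-en-5-ynoate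
Conditions: 16 (excess), CuI (cat.), NaI (cat.), Cs2CO3, DMF, 0 °C → rt
Reagents that add atoms: none
Why: Copper-catalysed alkynylation of the allylic bromide: the copper acetylide substitutes the primary C4 bromide and builds the C4–C5 bond; attack at C2 would destroy conjugation. Carbonate is too weak a base to deprotonate C4, so the skipped enyne and the C2=C3 geometry should persist (the descriptor changes from Z to E only because the priorities change).

Step 19
Reactants: 27 methyl (2E)-3-[2-(TBS-oxy)ethyl]hept-2-en-5-ynoate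
Product: 28 (2E)-3-[2-(TBS-oxy)ethyl]hept-2-en-5-ynoic acid
Conditions: Me3SnOH, 1,2-dichloroethane, 70 °C; dilute aq. HCl work-up
Reagents that add atoms: trimethyltin hydroxide, C[Sn](C)(C)O
Why: Ester cleavage with Me3SnOH, a neutral hydroxide carrier used for base-sensitive methyl esters; it avoids free hydroxide that could deprotonate the doubly activated C4 methylene.

Step 20
Reactants: 18 (5E,8S,10S,12S)-8,12-bis(TBS-oxy)-6-methylhenicos-5-en-2-yn-10-ol; 28 (2E)-3-[2-(TBS-oxy)ethyl]hept-2-en-5-ynoic acid
Product: 29 (5E,8S,10R,12S)-8,12-bis(TBS-oxy)-6-methylhenicos-5-en-2-yn-10-yl (2E)-3-[2-(TBS-oxy)ethyl]hept-2-en-5-ynoate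
Conditions: PPh3, DIAD, toluene, 0 °C → rt
Reagents that add atoms: none
Why: Mitsunobu esterification: the alcohol is activated as an alkoxyphosphonium ion and displaced by the carboxylate of 28 with inversion, which turns the 10S carbinol of 18 into the 13R centre of the target. The acid is never made into an acyl donor, so no vinylketene can form and C2=C3 and the C4 methylene keep their place.

Step 21
Reactants: 29 (5E,8S,10R,12S)-8,12-bis(TBS-oxy)-6-methylhenicos-5-en-2-yn-10-yl (2E)-3-[2-(TBS-oxy)ethyl]hept-2-en-5-ynoate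
Product: 30 (3E,9E,12S,14R)-12-(TBS-oxy)-14-[(2S)-2-(TBS-oxy)undecyl]-4-[2-(TBS-oxy)ethyl]-10-methyl-1-oxacyclotetradeca-3,9-dien-6-yn-2-one
Conditions: [Mo(≡CC6H4-4-OMe)(OSiPh3)3] (cat.), 5 Å molecular sieves, toluene (2 mM), rt → 60 °C
Reagents that add atoms: none
Why: Ring-closing alkyne metathesis: the molybdenum alkylidyne adds to one methyl-capped alkyne of 29 by [2+2] cycloaddition, and cycloreversion of the metallacyclobutadiene leaves the chain bound to molybdenum as a new alkylidyne; this adds to the second alkyne, and the second cycloreversion releases the C5≡C6 cycloalkyne while the two methyl caps leave as but-2-yne. The closest known reaction type is the closure of macrocyclic cycloalkynes from methyl-capped diynes with silanolate-ligated molybdenum alkylidynes. The single ring, the 14-membered lactone, closes end to end through the new C5–C6 triple bond between two sp carbons held by the propargylic methylenes C4 and C7. No stereocentre is formed, and C11, C13 and C15 are not touched. The step needs ring closure to win over acyclic diyne metathesis oligomerisation; this is secured by 2 mM dilution, by the sieves that trap but-2-yne and make each productive turnover irreversible, and by the two trisubstituted alkenes and the ester, which remove rotors from the chain and turn its ends towards each other. It also needs the catalyst to leave the alkenes, the enoate and the activated methylenes alone: alkylidynes do not engage alkenes, and no carbene, hydride or base is present that could move C2=C3 or C8=C9 through C4 or C7. A 14-membered ring holds the linear C4–C5≡C6–C7 unit without strain, so the equilibrium lies with the ring once but-2-yne is removed.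

Step 22
Reactants: 30 (3E,9E,12S,14R)-12-(TBS-oxy)-14-[(2S)-2-(TBS-oxy)undecyl]-4-[2-(TBS-oxy)ethyl]-10-methyl-1-oxacyclotetradeca-3,9-dien-6-yn-2-one
Product: 33 (3E,6E,9E,12S,14R)-12-(TBS-oxy)-14-[(2S)-2-(TBS-oxy)undecyl]-4-[2-(TBS-oxy)ethyl]-10-methyl-1-oxacyclotetradeca-3,6,9-trien-2-one, via C5-silyl alkenylsilane 31 (not isolated), via C6-silyl alkenylsilane 32 (not isolated)
Conditions: (EtO)3SiH, [Cp*Ru(MeCN)3]PF6 (cat.), CH2Cl2, 0 °C → rt; concentrate; AgF, THF/MeOH/H2O, rt, dark
Reagents that add atoms: none
Why: Ruthenium-catalysed trans-hydrosilylation delivers H and Si to opposite faces of the alkyne, so C4 and C7 end trans whichever carbon takes silicon. Silver fluoride then replaces silicon by hydrogen with retention (protodesilylation), which gives the E alkene from both regioisomers; the cationic ruthenium catalyst is not expected to hydrosilylate the trisubstituted alkenes or the enoate.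

Step 23
Reactants: 33 (3E,6E,9E,12S,14R)-12-(TBS-oxy)-14-[(2S)-2-(TBS-oxy)undecyl]-4-[2-(TBS-oxy)ethyl]-10-methyl-1-oxacyclotetradeca-3,6,9-trien-2-one
Product: 34 (3E,6E,9E,12S,14R)-12-(TBS-oxy)-14-[(2S)-2-(TBS-oxy)undecyl]-4-(2-hydroxyethyl)-10-methyl-1-oxacyclotetradeca-3,6,9-trien-2-one
Conditions: HF·pyridine, pyridine, THF, 0 °C
Reagents that add atoms: none
Why: Buffered HF·pyridine cleaves the unhindered primary silyl ether faster than the two secondary ones; the medium is not basic, so the skipped triene and the lactone are not disturbed.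

Step 24
Reactants: 34 (3E,6E,9E,12S,14R)-12-(TBS-oxy)-14-[(2S)-2-(TBS-oxy)undecyl]-4-(2-hydroxyethyl)-10-methyl-1-oxacyclotetradeca-3,6,9-trien-2-one
Product: 35 2-[(3E,6E,9E,12S,14R)-12-(TBS-oxy)-14-[(2S)-2-(TBS-oxy)undecyl]-10-methyl-2-oxo-1-oxacyclotetradeca-3,6,9-trien-4-yl]acetaldehyde
Conditions: DMP, NaHCO3, CH2Cl2, 0 °C
Reagents that add atoms: none
Why: Dess–Martin oxidation under buffered conditions gives the β,γ-unsaturated aldehyde without base; it is taken on at once to keep C2=C3 from moving towards the aldehyde.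

Step 25
Reactants: 35 2-[(3E,6E,9E,12S,14R)-12-(TBS-oxy)-14-[(2S)-2-(TBS-oxy)undecyl]-10-methyl-2-oxo-1-oxacyclotetradeca-3,6,9-trien-4-yl]acetaldehyde
Product: 36 2-[(3E,6E,9E,12S,14R)-12-(TBS-oxy)-14-[(2S)-2-(TBS-oxy)undecyl]-10-methyl-2-oxo-1-oxacyclotetradeca-3,6,9-trien-4-yl]acetic acid
Conditions: NaClO2, NaH2PO4, 2-methylbut-2-ene, t-BuOH/H2O, 0 °C
Reagents that add atoms: sodium chlorite, [Na+].[O-]Cl=O
Why: Pinnick oxidation: chlorite at about pH 4 oxidises only the aldehyde, and the alkene scavenger removes hypochlorite before it can reach the ring alkenes. The weakly acidic medium keeps the glutaconate system from isomerising.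

Step 26
Reactants: 36 2-[(3E,6E,9E,12S,14R)-12-(TBS-oxy)-14-[(2S)-2-(TBS-oxy)undecyl]-10-methyl-2-oxo-1-oxacyclotetradeca-3,6,9-trien-4-yl]acetic acid
Product: 37 2-[(3E,6E,9E,12S,14R)-12-hydroxy-14-[(2S)-2-hydroxyundecyl]-10-methyl-2-oxo-1-oxacyclotetradeca-3,6,9-trien-4-yl]acetic acid
Conditions: HF·pyridine, THF, 0 °C → rt
Reagents that add atoms: none
Why: Acidic fluoride removes the two secondary TBS ethers without base, so neither the glutaconate double bond nor the lactone position (acyl shift to O11 or O15) should change.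

## Compound list

1 | decanal | CCCCCCCCCC=O | starting material
2 | (4S)-tridec-1-en-4-ol | CCCCCCCCC[C@H](O)CC=C | intermediate
3 | (4S)-4-(TBS-oxy)tridec-1-ene | CCCCCCCCC[C@H](O[Si](C)(C)C(C)(C)C)CC=C | intermediate
4 | 3-[(2S)-2-(TBS-oxy)undecyl]-1,2,4-trioxolane (secondary ozonide of 3, ring carbon unassigned) | CCCCCCCCC[C@H](O[Si](C)(C)C(C)(C)C)CC1OCOO1 | intermediate
5 | (3S)-3-(TBS-oxy)dodecanal | CCCCCCCCC[C@H](O[Si](C)(C)C(C)(C)C)CC=O | intermediate
6 | (4R,6S)-6-(TBS-oxy)pentadec-1-en-4-ol | CCCCCCCCC[C@H](O[Si](C)(C)C(C)(C)C)C[C@H](O)CC=C | intermediate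
7 | (4R,6S)-6-(TBS-oxy)-4-(TES-oxy)pentadec-1-ene | CCCCCCCCC[C@H](O[Si](C)(C)C(C)(C)C)C[C@H](O[Si](CC)(CC)CC)CC=C | intermediate
8 | 3-[(2S,4S)-4-(TBS-oxy)-2-(TES-oxy)tridecyl]-1,2,4-trioxolane (secondary ozonide of 7, ring carbon unassigned) | CCCCCCCCC[C@H](O[Si](C)(C)C(C)(C)C)C[C@H](O[Si](CC)(CC)CC)CC1OCOO1 | intermediate
9 | (3S,5S)-5-(TBS-oxy)-3-(TES-oxy)tetradecanal | CCCCCCCCC[C@H](O[Si](C)(C)C(C)(C)C)C[C@H](O[Si](CC)(CC)CC)CC=O | intermediate
10 | (4S,6R,8S)-8-(TBS-oxy)-6-(TES-oxy)heptadec-1-yn-4-ol | CCCCCCCCC[C@H](O[Si](C)(C)C(C)(C)C)C[C@H](O[Si](CC)(CC)CC)C[C@@H](O)CC#C | intermediate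
11 | (4S,6S,8S)-4,8-bis(TBS-oxy)-6-(TES-oxy)heptadec-1-yne | CCCCCCCCC[C@H](O[Si](C)(C)C(C)(C)C)C[C@H](O[Si](CC)(CC)CC)C[C@@H](O[Si](C)(C)C(C)(C)C)CC#C | intermediate
12 | [(1E,4S,6S,8S)-4,8-bis(TBS-oxy)-2-methyl-6-(TES-oxy)heptadec-1-en-1-yl]dimethylalane | CCCCCCCCC[C@H](O[Si](C)(C)C(C)(C)C)C[C@H](O[Si](CC)(CC)CC)C[C@@H](O[Si](C)(C)C(C)(C)C)C/C(C)=C/[Al](C)C | intermediate
13 | lithium butyl(dimethyl)[(1E,4S,6S,8S)-4,8-bis(TBS-oxy)-2-methyl-6-(TES-oxy)heptadec-1-en-1-yl]aluminate | [Li+].CCCCCCCCC[C@H](O[Si](C)(C)C(C)(C)C)C[C@H](O[Si](CC)(CC)CC)C[C@@H](O[Si](C)(C)C(C)(C)C)C/C(C)=C/[Al-](C)(C)CCCC | intermediate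
14 | (2E,5S,7S,9S)-5,9-bis(TBS-oxy)-3-methyl-7-(TES-oxy)octadec-2-en-1-ol | CCCCCCCCC[C@H](O[Si](C)(C)C(C)(C)C)C[C@H](O[Si](CC)(CC)CC)C[C@@H](O[Si](C)(C)C(C)(C)C)C/C(C)=C/CO | intermediate
15 | (2E,5S,7S,9S)-1-bromo-5,9-bis(TBS-oxy)-3-methyl-7-(TES-oxy)octadec-2-ene | CCCCCCCCC[C@H](O[Si](C)(C)C(C)(C)C)C[C@H](O[Si](CC)(CC)CC)C[C@@H](O[Si](C)(C)C(C)(C)C)C/C(C)=C/CBr | intermediate
16 | propyne | CC#C | starting material
17 | (5E,8S,10S,12S)-8,12-bis(TBS-oxy)-6-methyl-10-(TES-oxy)henicos-5-en-2-yne | CCCCCCCCC[C@H](O[Si](C)(C)C(C)(C)C)C[C@H](O[Si](CC)(CC)CC)C[C@@H](O[Si](C)(C)C(C)(C)C)C/C(C)=C/CC#CC | intermediate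
18 | (5E,8S,10S,12S)-8,12-bis(TBS-oxy)-6-methylhenicos-5-en-2-yn-10-ol | CCCCCCCCC[C@H](O[Si](C)(C)C(C)(C)C)C[C@H](O)C[C@@H](O[Si](C)(C)C(C)(C)C)C/C(C)=C/CC#CC | intermediate
19 | tert-butyl(but-3-yn-1-yloxy)dimethylsilane | C#CCCO[Si](C)(C)C(C)(C)C | starting material
20 | lithium 4-(TBS-oxy)but-1-yn-1-ide (lithium acetylide of 19) | [Li]C#CCCO[Si](C)(C)C(C)(C)C | intermediate
21 | methyl 5-(TBS-oxy)pent-2-ynoate | COC(=O)C#CCCO[Si](C)(C)C(C)(C)C | intermediate
22 | methyl (2Z)-3-iodo-5-(TBS-oxy)pent-2-enoate | COC(=O)/C=C(\I)CCO[Si](C)(C)C(C)(C)C | intermediate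
23 | methyl (2Z)-4-hydroxy-3-[2-(TBS-oxy)ethyl]but-2-enoate | COC(=O)/C=C(\CO)CCO[Si](C)(C)C(C)(C)C | intermediate
24 | 4-[2-(TBS-oxy)ethyl]furan-2(5H)-one | O=C1C=C(CCO[Si](C)(C)C(C)(C)C)CO1 | intermediate
25 | methyl (2Z)-4-bromo-3-(2-hydroxyethyl)but-2-enoate | COC(=O)/C=C(\CBr)CCO | intermediate
26 | methyl (2Z)-4-bromo-3-[2-(TBS-oxy)ethyl]but-2-enoate | COC(=O)/C=C(\CBr)CCO[Si](C)(C)C(C)(C)C | intermediate
27 | methyl (2E)-3-[2-(TBS-oxy)ethyl]hept-2-en-5-ynoate | COC(=O)/C=C(\CC#CC)CCO[Si](C)(C)C(C)(C)C | intermediate
28 | (2E)-3-[2-(TBS-oxy)ethyl]hept-2-en-5-ynoic acid | OC(=O)/C=C(\CC#CC)CCO[Si](C)(C)C(C)(C)C | intermediate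
29 | (5E,8S,10R,12S)-8,12-bis(TBS-oxy)-6-methylhenicos-5-en-2-yn-10-yl (2E)-3-[2-(TBS-oxy)ethyl]hept-2-en-5-ynoate | CCCCCCCCC[C@H](O[Si](C)(C)C(C)(C)C)C[C@@H](OC(=O)/C=C(CCO[Si](C)(C)C(C)(C)C)\CC#CC)C[C@@H](O[Si](C)(C)C(C)(C)C)C/C(C)=C/CC#CC | intermediate
30 | (3E,9E,12S,14R)-12-(TBS-oxy)-14-[(2S)-2-(TBS-oxy)undecyl]-4-[2-(TBS-oxy)ethyl]-10-methyl-1-oxacyclotetradeca-3,9-dien-6-yn-2-one | CCCCCCCCC[C@H](O[Si](C)(C)C(C)(C)C)C[C@@H]1C[C@@H](O[Si](C)(C)C(C)(C)C)C/C(C)=C/CC#CC/C(CCO[Si](C)(C)C(C)(C)C)=C\C(=O)O1 | intermediate
31 | alkenylsilane of 30 with Si(OEt)3 on C5 and H on C6, trans to each other (C4 and C7 trans) | CCCCCCCCC[C@H](O[Si](C)(C)C(C)(C)C)C[C@@H]1C[C@@H](O[Si](C)(C)C(C)(C)C)C/C(C)=C/C/C=C(\[Si](OCC)(OCC)OCC)/C/C(CCO[Si](C)(C)C(C)(C)C)=C\C(=O)O1 | intermediate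
32 | alkenylsilane of 30 with Si(OEt)3 on C6 and H on C5, trans to each other (C4 and C7 trans) | CCCCCCCCC[C@H](O[Si](C)(C)C(C)(C)C)C[C@@H]1C[C@@H](O[Si](C)(C)C(C)(C)C)C/C(C)=C/C/C([Si](OCC)(OCC)OCC)=C/C/C(CCO[Si](C)(C)C(C)(C)C)=C\C(=O)O1 | intermediate
33 | (3E,6E,9E,12S,14R)-12-(TBS-oxy)-14-[(2S)-2-(TBS-oxy)undecyl]-4-[2-(TBS-oxy)ethyl]-10-methyl-1-oxacyclotetradeca-3,6,9-trien-2-one | CCCCCCCCC[C@H](O[Si](C)(C)C(C)(C)C)C[C@@H]1C[C@@H](O[Si](C)(C)C(C)(C)C)C/C(C)=C/C/C=C/C/C(CCO[Si](C)(C)C(C)(C)C)=C\C(=O)O1 | intermediate
34 | (3E,6E,9E,12S,14R)-12-(TBS-oxy)-14-[(2S)-2-(TBS-oxy)undecyl]-4-(2-hydroxyethyl)-10-methyl-1-oxacyclotetradeca-3,6,9-trien-2-one | CCCCCCCCC[C@H](O[Si](C)(C)C(C)(C)C)C[C@@H]1C[C@@H](O[Si](C)(C)C(C)(C)C)C/C(C)=C/C/C=C/C/C(CCO)=C\C(=O)O1 | intermediate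
35 | 2-[(3E,6E,9E,12S,14R)-12-(TBS-oxy)-14-[(2S)-2-(TBS-oxy)undecyl]-10-methyl-2-oxo-1-oxacyclotetradeca-3,6,9-trien-4-yl]acetaldehyde | CCCCCCCCC[C@H](O[Si](C)(C)C(C)(C)C)C[C@@H]1C[C@@H](O[Si](C)(C)C(C)(C)C)C/C(C)=C/C/C=C/C/C(CC=O)=C\C(=O)O1 | intermediate
36 | 2-[(3E,6E,9E,12S,14R)-12-(TBS-oxy)-14-[(2S)-2-(TBS-oxy)undecyl]-10-methyl-2-oxo-1-oxacyclotetradeca-3,6,9-trien-4-yl]acetic acid | CCCCCCCCC[C@H](O[Si](C)(C)C(C)(C)C)C[C@@H]1C[C@@H](O[Si](C)(C)C(C)(C)C)C/C(C)=C/C/C=C/C/C(CC(=O)O)=C\C(=O)O1 | intermediate
37 | 2-[(3E,6E,9E,12S,14R)-12-hydroxy-14-[(2S)-2-hydroxyundecyl]-10-methyl-2-oxo-1-oxacyclotetradeca-3,6,9-trien-4-yl]acetic acid | CCCCCCCCC[C@H](O)C[C@@H]1C[C@@H](O)C/C(C)=C/C/C=C/C/C(CC(=O)O)=C\C(=O)O1 | target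

## Step count and least certain steps

Total step count: 26. Longest linear sequence: 19 steps (steps 1–12, then 20–26). The acid branch (steps 13–19) has 7 steps.

**Step 21 (key step).** The likeliest failure is acyclic diyne metathesis between two molecules, giving dimers and oligomers. The alkyne on C4 sits next to the fully substituted C3 and may be slow to enter the catalytic cycle, while the unhindered alkyne on C7 can homodimerise in the meantime. Traces of moisture would also hydrolyse the silanolate catalyst.

Fallback: close the ring at the ester bond. Bromide 15 is coupled with trimethylsilylacetylene under the copper conditions of step 11 to give the silyl-capped enyne F1, and potassium carbonate in methanol frees the terminal alkyne F2. Copper-catalysed alkynylation of bromide 26 with F2 builds the C4–C5 bond and gives the open-chain methyl ester F3, with C5≡C6 already in place. Removal of the TES group gives the hydroxy ester F4, and Me3SnOH gives the seco acid F5. Mitsunobu macrolactonisation of F5 at high dilution inverts C13 and returns to the route at cycloalkyne 30.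

**Step 16.** The opening may stop short or revert: the bromo acid formed first can re-close to the butenolide with loss of HBr before it is esterified, because the cis geometry holds carboxyl and CH2Br together. Slow methanolysis of the allylic bromide is a second drain.

Fallback: avoid the lactone by using a tert-butyl ester. Starting from 19, acylation of the lithium acetylide with di-tert-butyl dicarbonate gives the tert-butyl ynoate F6. Hydroiodination as in step 14 gives the tert-butyl Z-iodoenoate F7. Stille hydroxymethylation at moderate temperature gives the tert-butyl Z-hydroxy enoate F8, which lactonises far more slowly than 23. An Appel reaction gives the tert-butyl Z-bromo enoate F9, and alkynylation with 16 gives the tert-butyl enyne ester F10. Cleavage with TMSOTf and 2,6-lutidine returns to the route at acid 28.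

**Step 20.** The displacement at C13, which carries a branched chain on each side, may be slow. Elimination of the alkoxyphosphonium ion, or acylation through an acyloxyphosphonium ion with retention, would then compete and erode yield or configuration.

Fallback: separate inversion from ester formation. Alcohol 18 is inverted by a Mitsunobu reaction with 4-nitrobenzoic acid, a more acidic and smaller partner, to the 4-nitrobenzoate F11. Methanolysis with potassium carbonate gives the 10R alcohol F12. Acid 28 is converted with 1-chloro-N,N,2-trimethylprop-1-en-1-amine into the acid chloride F13, which acylates F12 with pyridine at low temperature and returns to the route at 29.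

**Step 7.** Facial control by the reagent may be incomplete against the β-silyloxy aldehyde. The allenylborane may also equilibrate with its propargyl isomer and give some allenyl carbinol.

Fallback: build C11 from an epoxide. Alkene 7 is epoxidised with mCPBA to the terminal epoxide F14 (both C11 epimers). Hydrolytic kinetic resolution with (S,S)-(salen)Co(OAc) (trivalent cobalt; salen = N,N′-bis(3,5-di-tert-butylsalicylidene)cyclohexane-1,2-diamine dianion) is then applied, using the antipode that should spare the 2R oxirane. It leaves the single epoxide F15 and turns the other epimer into the diol F16, which is discarded. Opening of F15 at C10 with lithium acetylide–ethylenediamine complex in DMSO returns to the route at 10.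

**Step 22.** The cationic ruthenium catalyst may bind the flanking alkenes and stall, or the protodesilylation may be slow for the regioisomer with silicon on C5, next to the branched C3. Prolonged contact with silver fluoride could then let the skipped alkenes migrate or strip the primary silyl ether.

Fallback: direct ruthenium-catalysed trans-hydrogenation of 30 (H2, [Cp*Ru(cod)Cl], CH2Cl2). It gives 33 without a silicon intermediate and needs no new compound; the process to watch there is over-reduction.

## Further compounds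

F1 | step 21 | trimethylsilyl-capped enyne from 15: (4E,7S,9S,11S)-7,11-bis(TBS-oxy)-5-methyl-9-(TES-oxy)-1-(trimethylsilyl)icos-4-en-1-yne | CCCCCCCCC[C@H](O[Si](C)(C)C(C)(C)C)C[C@H](O[Si](CC)(CC)CC)C[C@@H](O[Si](C)(C)C(C)(C)C)C/C(C)=C/CC#C[Si](C)(C)C
F2 | step 21 | (4E,7S,9S,11S)-7,11-bis(TBS-oxy)-5-methyl-9-(TES-oxy)icos-4-en-1-yne | CCCCCCCCC[C@H](O[Si](C)(C)C(C)(C)C)C[C@H](O[Si](CC)(CC)CC)C[C@@H](O[Si](C)(C)C(C)(C)C)C/C(C)=C/CC#C
F3 | step 21 | methyl (2E,8E,11S,13S,15S)-11,15-bis(TBS-oxy)-3-[2-(TBS-oxy)ethyl]-9-methyl-13-(TES-oxy)tetracosa-2,8-dien-5-ynoate | CCCCCCCCC[C@H](O[Si](C)(C)C(C)(C)C)C[C@H](O[Si](CC)(CC)CC)C[C@@H](O[Si](C)(C)C(C)(C)C)C/C(C)=C/CC#CC/C(CCO[Si](C)(C)C(C)(C)C)=C\C(=O)OC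
F4 | step 21 | methyl (2E,8E,11S,13S,15S)-11,15-bis(TBS-oxy)-3-[2-(TBS-oxy)ethyl]-13-hydroxy-9-methyltetracosa-2,8-dien-5-ynoate | CCCCCCCCC[C@H](O[Si](C)(C)C(C)(C)C)C[C@H](O)C[C@@H](O[Si](C)(C)C(C)(C)C)C/C(C)=C/CC#CC/C(CCO[Si](C)(C)C(C)(C)C)=C\C(=O)OC
F5 | step 21 | (2E,8E,11S,13S,15S)-11,15-bis(TBS-oxy)-3-[2-(TBS-oxy)ethyl]-13-hydroxy-9-methyltetracosa-2,8-dien-5-ynoic acid | CCCCCCCCC[C@H](O[Si](C)(C)C(C)(C)C)C[C@H](O)C[C@@H](O[Si](C)(C)C(C)(C)C)C/C(C)=C/CC#CC/C(CCO[Si](C)(C)C(C)(C)C)=C\C(=O)O
F6 | step 16 | tert-butyl 5-(TBS-oxy)pent-2-ynoate | CC(C)(C)OC(=O)C#CCCO[Si](C)(C)C(C)(C)C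
F7 | step 16 | tert-butyl (2Z)-3-iodo-5-(TBS-oxy)pent-2-enoate | CC(C)(C)OC(=O)/C=C(\I)CCO[Si](C)(C)C(C)(C)C
F8 | step 16 | tert-butyl (2Z)-4-hydroxy-3-[2-(TBS-oxy)ethyl]but-2-enoate | CC(C)(C)OC(=O)/C=C(\CO)CCO[Si](C)(C)C(C)(C)C
F9 | step 16 | tert-butyl (2Z)-4-bromo-3-[2-(TBS-oxy)ethyl]but-2-enoate | CC(C)(C)OC(=O)/C=C(\CBr)CCO[Si](C)(C)C(C)(C)C
F10 | step 16 | tert-butyl (2E)-3-[2-(TBS-oxy)ethyl]hept-2-en-5-ynoate | CC(C)(C)OC(=O)/C=C(\CC#CC)CCO[Si](C)(C)C(C)(C)C
F11 | step 20 | (5E,8S,10R,12S)-8,12-bis(TBS-oxy)-6-methylhenicos-5-en-2-yn-10-yl 4-nitrobenzoate | CCCCCCCCC[C@H](O[Si](C)(C)C(C)(C)C)C[C@@H](OC(=O)c1ccc(cc1)[N+](=O)[O-])C[C@@H](O[Si](C)(C)C(C)(C)C)C/C(C)=C/CC#CC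
F12 | step 20 | (5E,8S,10R,12S)-8,12-bis(TBS-oxy)-6-methylhenicos-5-en-2-yn-10-ol | CCCCCCCCC[C@H](O[Si](C)(C)C(C)(C)C)C[C@@H](O)C[C@@H](O[Si](C)(C)C(C)(C)C)C/C(C)=C/CC#CC
F13 | step 20 | (2E)-3-[2-(TBS-oxy)ethyl]hept-2-en-5-ynoyl chloride | ClC(=O)/C=C(\CC#CC)CCO[Si](C)(C)C(C)(C)C
F14 | step 7 | 2-[(2R,4S)-4-(TBS-oxy)-2-(TES-oxy)tridecyl]oxirane (both epimers at the oxirane carbon) | CCCCCCCCC[C@H](O[Si](C)(C)C(C)(C)C)C[C@H](O[Si](CC)(CC)CC)CC1CO1
F15 | step 7 | (2R)-2-[(2R,4S)-4-(TBS-oxy)-2-(TES-oxy)tridecyl]oxirane | CCCCCCCCC[C@H](O[Si](C)(C)C(C)(C)C)C[C@H](O[Si](CC)(CC)CC)C[C@@H]1CO1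
F16 | step 7 | (2S,4S,6S)-6-(TBS-oxy)-4-(TES-oxy)pentadecane-1,2-diol (by-product of the resolution) | CCCCCCCCC[C@H](O[Si](C)(C)C(C)(C)C)C[C@H](O[Si](CC)(CC)CC)C[C@H](O)CO
F0 | step 22 | none | none
A1 | alternative 1 | (3R,5S)-6-chloro-3,5-dihydroxyhexanal (rests as its six-membered lactol) | ClC[C@@H](O)C[C@@H](O)CC=O
A2 | alternative 1 | chloroacetaldehyde | ClCC=O
A3 | alternative 1 | acetaldehyde | CC=O
A4 | alternative 2 | 14-membered lactone with free C11 and C15 hydroxyls and a 2-(TBS-oxy)ethyl arm | CCCCCCCCC[C@H](O)C[C@@H]1C[C@@H](O)C/C(C)=C/C/C=C/C/C(CCO[Si](C)(C)C(C)(C)C)=C\C(=O)O1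
A5 | alternative 2 | open-chain 11,13-dihydroxy-15-oxo enal with a 2-(TBS-oxy)ethyl arm | CCCCCCCCCC(=O)C[C@@H](O)C[C@@H](O)C/C(C)=C/C/C=C/C/C(CCO[Si](C)(C)C(C)(C)C)=C\C=O
A6 | alternative 3 | tris-TBS 14-membered lactone (identical with 33) | CCCCCCCCC[C@H](O[Si](C)(C)C(C)(C)C)C[C@@H]1C[C@@H](O[Si](C)(C)C(C)(C)C)C/C(C)=C/C/C=C/C/C(CCO[Si](C)(C)C(C)(C)C)=C\C(=O)O1
A7 | alternative 3 | C13 (E)-5-(TBS-oxy)pent-2-enoate whose chain ends in a C6 methyl carbonate and a C4=C5 vinyl group (either C6 epimer) | CCCCCCCCC[C@H](O[Si](C)(C)C(C)(C)C)C[C@@H](OC(=O)/C=C/CCO[Si](C)(C)C(C)(C)C)C[C@@H](O[Si](C)(C)C(C)(C)C)C/C(C)=C/CC(OC(=O)OC)C=C
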